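**Retrosynthetic overview**
1. The target is read as epicatechin 3-O-gallate-(4β→8)-epigallocatechin 3-O-gallate-(4β→8)-catechin 3-O-gallate. The top and middle units are 2R,3R with the C4 aryl group trans to the 3-O-acyl group, and the bottom unit is 2R,3S. The last step is one global hydrogenolysis.
2. Key disconnection: ring C of the middle unit (O1–C2–C3–C4–C4a–C8a) is cut at C4a–C4 and O1–C2, and the lower interflavan bond C4–C8 is cut with it. This gives three components: a phenol (middle ring A already carrying the top unit at the future C8), an α-galloyloxycinnamaldehyde (C2–C3–C4, ring B, middle gallate) and the protected bottom unit.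
3. Enabling feature: O1, C8a, C4a and C4 sit on a phloroglucinol-type ring A and form a latent o-quinone methide, and C4 is a trioxybenzylic position next to the C3 O-galloyl group. A C3=C4 enol gallate can therefore be closed by oxa-6π electrocyclization, then protonated at C3 and arylated at C4 with the ester as neighbouring group.
4. Ring order: all aromatic rings and the pyran rings of the top and bottom units come with (−)-epicatechin, (+)-catechin and gallic acid derivatives. Ring C of the middle unit is the only skeletal ring that is made, and it is closed last.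
5. Fragments: the phenol comes from epicatechin by C8 bromine capping, C4 oxidation, galloylation and Friedel–Crafts coupling with 3,5-bis(benzyloxy)phenol. The enal comes from a gold-catalysed oxidative 1,2-acyloxy shift of a propargylic gallate.

Key step: step 11

Assumption: a single antipode of the chiral acid is used in step 11. No model predicts which antipode matches the (2R) relay for this substrate, so it is chosen by trial.

**Step 1**
Reactants: 1 (−)-epicatechin
Product: 2 5,7,3',4'-tetra-O-benzyl-(−)-epicatechin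
Conditions: BnBr (4.4 equiv), K2CO3, DMF, 0 °C → rt, Ar
Reagents that add atoms: benzyl bromide, BrCc1ccccc1
Why: Williamson ether synthesis in which only the four phenols are ionised by carbonate, so the 3-OH stays free, and the mild base at low temperature should leave C2 and C3 untouched.

**Step 2**
Reactants: 2 5,7,3',4'-tetra-O-benzyl-(−)-epicatechin
Product: 3 8-bromo-5,7,3',4'-tetra-O-benzyl-(−)-epicatechin
Conditions: NBS (1.0 equiv), CH2Cl2, −45 °C → rt
Reagents that add atoms: N-bromosuccinimide, O=C1CCC(=O)N1Br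
Why: Electrophilic aromatic bromination at C8, the most nucleophilic and least shielded carbon of ring A, and the bromine acts as a cap that keeps C8 from reacting as a nucleophile in steps 5 and 11.

**Step 3**
Reactants: 3 8-bromo-5,7,3',4'-tetra-O-benzyl-(−)-epicatechin
Product: 4 8-bromo-4β-(2-ethoxyethoxy)-5,7,3',4'-tetra-O-benzylepicatechin
Conditions: DDQ (2 equiv), 2-ethoxyethanol (5 equiv), CH2Cl2, rt
Reagents that add atoms: 2-ethoxyethanol, CCOCCO
Why: DDQ benzylic oxidation (hydride abstraction from C4, then capture of the ring-A-stabilised cation by the alcohol) in which attack from the β face, trans to the axial 3-OH, sets C4, a centre that serves only as a leaving-group position.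

**Step 4**
Reactants: 4 8-bromo-4β-(2-ethoxyethoxy)-5,7,3',4'-tetra-O-benzylepicatechin; 5 3,4,5-tris(benzyloxy)benzoic acid
Product: 6 top electrophile, the 3-O-[3,4,5-tris(benzyloxy)benzoyl] ester of 4
Conditions: DCC, DMAP, CH2Cl2, 0 °C → rt
Reagents that add atoms: none
Why: Steglich esterification acylates the hindered axial 3-OH under neutral conditions that spare the acid-labile 4-alkoxy group, with retention at C3.

**Step 5**
Reactants: 6 top electrophile; 7 3,5-bis(benzyloxy)phenol (4 equiv)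
Product: 8 top unit–ring A phenol, 8-bromo-5,7,3',4'-tetra-O-benzyl-4β-[2,4-bis(benzyloxy)-6-hydroxyphenyl]epicatechin 3-O-[3,4,5-tris(benzyloxy)benzoate]
Conditions: BF3·OEt2 (30 mol %), CH2Cl2, −78 → −20 °C
Reagents that add atoms: none
Why: Lewis-acid Friedel–Crafts alkylation of the interflavan type, in which the α-face 3-O-galloyl carbonyl assists ionisation so the phenol attacks C4 from the β face (3,4-trans), through the carbon between OH and OBn, which is less crowded than the carbon between two OBn groups and occurs twice.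

**Step 6**
Reactants: 9 (+)-catechin
Product: 10 5,7,3',4'-tetra-O-benzyl-(+)-catechin
Conditions: BnBr (4.4 equiv), K2CO3, DMF, 0 °C → rt, Ar
Reagents that add atoms: benzyl bromide, BrCc1ccccc1
Why: Williamson ether synthesis selective for the four phenols, as in step 1, with no stereocentre touched.

**Step 7**
Reactants: 10 5,7,3',4'-tetra-O-benzyl-(+)-catechin; 5 3,4,5-tris(benzyloxy)benzoic acid
Product: 11 bottom nucleophile, 5,7,3',4'-tetra-O-benzyl-(+)-catechin 3-O-[3,4,5-tris(benzyloxy)benzoate]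
Conditions: DCC, DMAP, CH2Cl2, 0 °C → rt
Reagents that add atoms: none
Why: Steglich esterification of the equatorial 3-OH with retention, leaving C8–H as the nucleophilic position.

**Step 8**
Reactants: 12 3,4,5-tris(benzyloxy)benzaldehyde
Product: 13 rac-1-[3,4,5-tris(benzyloxy)phenyl]prop-2-yn-1-ol
Conditions: HC≡CMgBr (1.3 equiv), THF, 0 °C; then H2O
Reagents that add atoms: ethynylmagnesium bromide, C#C[Mg]Br
Why: Grignard 1,2-addition to the aldehyde, where the racemic carbinol centre is acceptable because step 10 erases it.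

**Step 9**
Reactants: 13 rac-1-[3,4,5-tris(benzyloxy)phenyl]prop-2-yn-1-ol; 5 3,4,5-tris(benzyloxy)benzoic acid
Product: 14 rac-1-[3,4,5-tris(benzyloxy)phenyl]prop-2-yn-1-yl 3,4,5-tris(benzyloxy)benzoate
Conditions: DCC, DMAP, CH2Cl2, 0 °C → rt
Reagents that add atoms: none
Why: Steglich esterification under neutral conditions avoids ionisation of the electron-rich propargylic alcohol.

**Step 10**
Reactants: 14 rac-propargylic gallate
Product: 15 (Z)-3-oxo-1-[3,4,5-tris(benzyloxy)phenyl]prop-1-en-2-yl 3,4,5-tris(benzyloxy)benzoate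
Conditions: (Ph3P)AuNTf2 (5 mol %), 8-methylquinoline N-oxide (1.5 equiv), ClCH2CH2Cl, rt
Reagents that add atoms: 8-methylquinoline N-oxide, Cc1cccc2ccc[n+]([O-])c12
Why: Gold-catalysed oxidative rearrangement of a propargylic carboxylate, in which oxygen transfer to the terminal alkyne carbon and the 1,2-acyloxy shift converge in either order on the α-acyloxy enal, expected as the less strained (Z) isomer with aryl trans to CHO.

**Step 11**
Reactants: 8 top unit–ring A phenol; 15 (Z)-α-galloyloxy enal (1.1 equiv); 11 bottom nucleophile (3 equiv, added in the second stage)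
Product: 20 perbenzylated 8-bromo trimer, via benzodioxaborin 16 (not isolated), via vinylogous o-quinone methide 17 (not isolated), via flav-3-en-3-yl gallate 18 (not isolated), via dioxolanylium ion 19 (not isolated)
Conditions: PhB(OH)2 (1.2 equiv), EtCO2H (30 mol %), 4 Å MS, toluene, 90 °C; then −40 °C, 11, 3,3'-bis(2,4,6-triisopropylphenyl)-1,1'-binaphthyl-2,2'-diyl N-triflylphosphoramide (20 mol %, enantiomer giving 2R in the middle unit), toluene/CH2Cl2, −40 → 0 °C
Reagents that add atoms: none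
Why: Proposed new method: PhB(OH)2 ties the free C8a–OH of 8 to the aldehyde of 15 so that only the ortho carbon C4a attacks C4 (benzodioxaborin 16), thermal extrusion of PhBO gives the vinylogous o-quinone methide 17, and a thermal disrotatory oxa-6π electrocyclization (O1–C2 bond) closes ring C as the enol gallate 18, which up to here is the known boronic-acid-templated phenol/enal route to 2H-chromenes. New is the telescoped hydroarylation of this enol ester: the acid protonates C3 rather than C4 because the charge then rests at C4 on the 5,7,8a-trioxygenated ring A, the galloyl carbonyl closes on C4 (5-ring neighbouring-group participation) to the cis-fused dioxolanylium ion 19, and C8 of 11 opens 19 at C4 in a Friedel–Crafts step, the closest known reactions being the acid-induced 4-arylation of simple flav-3-enes and the Lewis-acid coupling of 4-alkoxyflavan-3-yl esters with flavan-3-ols. The three new stereocentres form a relay: allylic strain with the 3-acyloxy group holds the C2 aryl group of 18 pseudoaxial, so the proton reaches C3 from the β face opposite to it and pushes the O-galloyl group to the α face (2,3-cis), and the bridge of 19 on that α face leaves only the β face of C4 open (3,4-trans). The absolute sense rests on C2, whose epimers interconvert under acid through 17 and its conjugate acid, and the chiral acid is meant to protonate the (2R) epimer faster (dynamic kinetic resolution, related to chiral-ion-pair closures of 2H-chromenes), while any product of the (2S) relay is a diastereomer that chromatography removes because 8 and 11 are single enantiomers. The step needs the C4 cation to meet C8 of 11 only, which the substrate secures since C8 of the middle ring A carries the top unit, C8 of the top unit carries bromine, every remaining C6–H lies between two benzyloxy groups, and 11 is present in excess. Arylation of the ring-opened allyl cation is the competing path and should stay behind because that cation is far more delocalised and its capture is reversible, whereas formation of 19 drains the equilibrium.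

**Step 12**
Reactants: 20 perbenzylated 8-bromo trimer
Product: 21 target, CNP0321910.1
Conditions: H2 (1 atm), Pd(OH)2/C, NaOAc (1.5 equiv), THF/MeOH/H2O, rt; filtration under Ar, Sephadex LH-20, lyophilisation
Reagents that add atoms: none
Why: Catalytic hydrogenolysis cleaves all 22 aryl benzyl ethers and the aryl C–Br cap in one operation, while the acetate buffer takes up HBr, so the esters, both interflavan bonds and all eight stereocentres should remain untouched.

**Compound list**
1 | (−)-epicatechin, (2R,3R) | C1c2c(O)cc(O)cc2O[C@H](c2ccc(O)c(O)c2)[C@@H]1O | starting material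
2 | 5,7,3',4'-tetra-O-benzyl-(−)-epicatechin | C3c4c(OCc9ccccc9)cc(OCc9ccccc9)cc4O[C@H](c7ccc(OCc9ccccc9)c(OCc9ccccc9)c7)[C@@H]3O | intermediate
3 | 8-bromo-5,7,3',4'-tetra-O-benzyl-(−)-epicatechin | C3c4c(OCc9ccccc9)cc(OCc9ccccc9)c(Br)c4O[C@H](c7ccc(OCc9ccccc9)c(OCc9ccccc9)c7)[C@@H]3O | intermediate
4 | 8-bromo-4β-(2-ethoxyethoxy)-5,7,3',4'-tetra-O-benzylepicatechin (4-OR trans to 3-OH) | CCOCCO[C@H]3c4c(OCc9ccccc9)cc(OCc9ccccc9)c(Br)c4O[C@H](c7ccc(OCc9ccccc9)c(OCc9ccccc9)c7)[C@@H]3O | intermediate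
5 | 3,4,5-tris(benzyloxy)benzoic acid | OC(=O)c1cc(OCc9ccccc9)c(OCc9ccccc9)c(OCc9ccccc9)c1 | starting material
6 | top electrophile: 3-O-[3,4,5-tris(benzyloxy)benzoyl] ester of 4 | CCOCCO[C@H]3c4c(OCc9ccccc9)cc(OCc9ccccc9)c(Br)c4O[C@H](c7ccc(OCc9ccccc9)c(OCc9ccccc9)c7)[C@@H]3OC(=O)c8cc(OCc9ccccc9)c(OCc9ccccc9)c(OCc9ccccc9)c8 | intermediate
7 | 3,5-bis(benzyloxy)phenol | Oc1cc(OCc9ccccc9)cc(OCc9ccccc9)c1 | starting material
8 | top unit–ring A phenol: (2R,3R)-8-bromo-5,7-bis(benzyloxy)-2-[3,4-bis(benzyloxy)phenyl]-4β-[2,4-bis(benzyloxy)-6-hydroxyphenyl]chroman-3-yl 3,4,5-tris(benzyloxy)benzoate (4-aryl trans to 3-O-acyl) | Oc1cc(OCc9ccccc9)cc(OCc9ccccc9)c1[C@H]3c4c(OCc9ccccc9)cc(OCc9ccccc9)c(Br)c4O[C@H](c7ccc(OCc9ccccc9)c(OCc9ccccc9)c7)[C@@H]3OC(=O)c8cc(OCc9ccccc9)c(OCc9ccccc9)c(OCc9ccccc9)c8 | intermediate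
9 | (+)-catechin, (2R,3S) | C1c2c(O)cc(O)cc2O[C@H](c2ccc(O)c(O)c2)[C@H]1O | starting material
10 | 5,7,3',4'-tetra-O-benzyl-(+)-catechin | C3c4c(OCc9ccccc9)cc(OCc9ccccc9)cc4O[C@H](c7ccc(OCc9ccccc9)c(OCc9ccccc9)c7)[C@H]3O | intermediate
11 | bottom nucleophile: 5,7,3',4'-tetra-O-benzyl-(+)-catechin 3-O-[3,4,5-tris(benzyloxy)benzoate] | C3c4c(OCc9ccccc9)cc(OCc9ccccc9)cc4O[C@H](c7ccc(OCc9ccccc9)c(OCc9ccccc9)c7)[C@H]3OC(=O)c8cc(OCc9ccccc9)c(OCc9ccccc9)c(OCc9ccccc9)c8 | intermediate
12 | 3,4,5-tris(benzyloxy)benzaldehyde | O=Cc1cc(OCc9ccccc9)c(OCc9ccccc9)c(OCc9ccccc9)c1 | starting material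
13 | rac-1-[3,4,5-tris(benzyloxy)phenyl]prop-2-yn-1-ol | C#CC(O)c1cc(OCc9ccccc9)c(OCc9ccccc9)c(OCc9ccccc9)c1 | intermediate
14 | rac-1-[3,4,5-tris(benzyloxy)phenyl]prop-2-yn-1-yl 3,4,5-tris(benzyloxy)benzoate | C#CC(OC(=O)c1cc(OCc9ccccc9)c(OCc9ccccc9)c(OCc9ccccc9)c1)c1cc(OCc9ccccc9)c(OCc9ccccc9)c(OCc9ccccc9)c1 | intermediate
15 | (Z)-3-oxo-1-[3,4,5-tris(benzyloxy)phenyl]prop-1-en-2-yl 3,4,5-tris(benzyloxy)benzoate (aryl trans to CHO) | O=C/C(OC(=O)c1cc(OCc9ccccc9)c(OCc9ccccc9)c(OCc9ccccc9)c1)=C/c1cc(OCc9ccccc9)c(OCc9ccccc9)c(OCc9ccccc9)c1 | intermediate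
16 | 2-phenyl-4H-1,3,2-benzodioxaborin from 8, 15 and PhB(OH)2 (C4 unassigned, 4-alkenyl group = enol gallate side chain) | c1ccccc1B6Oc5c([C@H]3c4c(OCc9ccccc9)cc(OCc9ccccc9)c(Br)c4O[C@H](c7ccc(OCc9ccccc9)c(OCc9ccccc9)c7)[C@@H]3OC(=O)c8cc(OCc9ccccc9)c(OCc9ccccc9)c(OCc9ccccc9)c8)c(OCc9ccccc9)cc(OCc9ccccc9)c5C(O6)/C(OC(=O)c8cc(OCc9ccccc9)c(OCc9ccccc9)c(OCc9ccccc9)c8)=C/c7cc(OCc9ccccc9)c(OCc9ccccc9)c(OCc9ccccc9)c7 | intermediate
17 | vinylogous o-quinone methide (C3 cis to the C8a carbonyl, ring B trans to C4) | O=C1C([C@H]3c4c(OCc9ccccc9)cc(OCc9ccccc9)c(Br)c4O[C@H](c7ccc(OCc9ccccc9)c(OCc9ccccc9)c7)[C@@H]3OC(=O)c8cc(OCc9ccccc9)c(OCc9ccccc9)c(OCc9ccccc9)c8)=C(OCc9ccccc9)C=C(OCc9ccccc9)/C1=C/C(OC(=O)c8cc(OCc9ccccc9)c(OCc9ccccc9)c(OCc9ccccc9)c8)=C/c7cc(OCc9ccccc9)c(OCc9ccccc9)c(OCc9ccccc9)c7 | intermediate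
18 | flav-3-en-3-yl gallate carrying the top unit at C8 (productive 2R epimer drawn; the C2 epimers interconvert) | O=C(OC1=Cc2c(OCc9ccccc9)cc(OCc9ccccc9)c([C@H]3c4c(OCc9ccccc9)cc(OCc9ccccc9)c(Br)c4O[C@H](c7ccc(OCc9ccccc9)c(OCc9ccccc9)c7)[C@@H]3OC(=O)c8cc(OCc9ccccc9)c(OCc9ccccc9)c(OCc9ccccc9)c8)c2O[C@@H]1c7cc(OCc9ccccc9)c(OCc9ccccc9)c(OCc9ccccc9)c7)c8cc(OCc9ccccc9)c(OCc9ccccc9)c(OCc9ccccc9)c8 | intermediate
19 | cis-fused 2-aryl-1,3-dioxolan-2-ylium ion across C3–C4 on the α face (counter-ion: anion of the chiral acid) | [O+]5=C(O[C@@H]1[C@H]5c2c(OCc9ccccc9)cc(OCc9ccccc9)c([C@H]3c4c(OCc9ccccc9)cc(OCc9ccccc9)c(Br)c4O[C@H](c7ccc(OCc9ccccc9)c(OCc9ccccc9)c7)[C@@H]3OC(=O)c8cc(OCc9ccccc9)c(OCc9ccccc9)c(OCc9ccccc9)c8)c2O[C@@H]1c7cc(OCc9ccccc9)c(OCc9ccccc9)c(OCc9ccccc9)c7)c8cc(OCc9ccccc9)c(OCc9ccccc9)c(OCc9ccccc9)c8 | intermediate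
20 | perbenzylated 8-bromo trimer (22 benzyl ethers, Br at C8 of the top unit; all eight stereocentres as in the target) | O=C(O[C@@H]1[C@@H](c5c(OCc9ccccc9)cc(OCc9ccccc9)c6c5O[C@H](c7ccc(OCc9ccccc9)c(OCc9ccccc9)c7)[C@@H](OC(=O)c8cc(OCc9ccccc9)c(OCc9ccccc9)c(OCc9ccccc9)c8)C6)c2c(OCc9ccccc9)cc(OCc9ccccc9)c([C@H]3c4c(OCc9ccccc9)cc(OCc9ccccc9)c(Br)c4O[C@H](c7ccc(OCc9ccccc9)c(OCc9ccccc9)c7)[C@@H]3OC(=O)c8cc(OCc9ccccc9)c(OCc9ccccc9)c(OCc9ccccc9)c8)c2O[C@@H]1c7cc(OCc9ccccc9)c(OCc9ccccc9)c(OCc9ccccc9)c7)c8cc(OCc9ccccc9)c(OCc9ccccc9)c(OCc9ccccc9)c8 | intermediate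
21 | CNP0321910.1, epicatechin 3-O-gallate-(4β→8)-epigallocatechin 3-O-gallate-(4β→8)-catechin 3-O-gallate | O=C(O[C@@H]1[C@@H](c2c(O)cc(O)c3c2O[C@H](c2ccc(O)c(O)c2)[C@@H](OC(=O)c2cc(O)c(O)c(O)c2)C3)c2c(O)cc(O)c([C@H]3c4c(O)cc(O)cc4O[C@H](c4ccc(O)c(O)c4)[C@@H]3OC(=O)c3cc(O)c(O)c(O)c3)c2O[C@@H]1c1cc(O)c(O)c(O)c1)c1cc(O)c(O)c(O)c1 | target

**Step count and risks**
Total step count: 12.
Longest linear sequence: 7 steps (1, 2, 3, 4, 5, 11, 12).

Steps most likely to fail:

Step 11.
- Risks: the chiral acid may not discriminate well enough between the interconverting C2 epimers. The nucleophile may capture the ring-opened allyl cation before C3 is protonated. Hydride transfer between flavene molecules (disproportionation) may also intervene.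
- Fallback, built from known reaction types, sets out from 8 and 15 and comes back at 20. Only the boronic-acid-templated first stage is run, and the flav-3-en-3-yl gallate 18 is isolated as its mixture of C2 epimers.
- Homogeneous hydrogenation of the enol ester with [Rh(cod)((R,R)-Me-DuPhos)]BF4 and H2 (30 bar) in CH2Cl2 leaves benzyl ethers and the aryl bromide alone. It should add both hydrogens to the face of C3=C4 opposite to the C2 aryl group (2,3-cis). Chromatography then separates the (2R,3R) protected dimer F1 from its (2S,3S) diastereomer.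
- DDQ and 2-ethoxyethanol in CH2Cl2 oxidise the only remaining C4 methylene group to the 4β-(2-ethoxyethoxy) dimer F2. TMSOTf in CH2Cl2 at −78 °C couples F2 with an excess of 11 to give 20, with the same neighbouring-group control of C4.

Step 5.
- Risks: attack through the carbon para to the hydroxyl group (between the two benzyloxy groups), or a second alkylation of the product.
- Fallback sets out from 6 and 7 and comes back at 8. The C–C bond is made by O→C migration, as known from aryl C-glycoside synthesis, instead of by direct intermolecular substitution.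
- Catalytic camphorsulfonic acid with 4 Å MS in CH2Cl2 at −20 °C first exchanges the 4-alkoxy group for the phenolic oxygen under kinetic control, giving the 4β-aryl ether F3.
- After isolation, BF3·OEt2 in CH2Cl2 (−78 → 0 °C) re-ionises F3. Ion-pair return can deliver the flavanyl cation only to a carbon ortho to the phenolic oxygen, from the β face under galloyl participation.

Step 12.
- Risks: bromide may slow the catalyst so that benzyl ether cleavage stays incomplete. Acid may also cleave the interflavan bonds once the phenols are free and HBr is released.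
- Fallback sets out from 20 and comes back at 21, with dehalogenation and debenzylation separated. Radical reduction with Bu3SnH and AIBN in toluene at 80 °C removes the bromine at the fully protected, acid-stable stage and gives the bromine-free perbenzyl trimer F4.
- F4 is then debenzylated under halide-free neutral conditions (H2, Pd(OH)2/C, THF/MeOH/H2O, rt) to 21.

**Further compounds**
F1 | step 11 | protected dimer, 8-bromo-tetra-O-benzyl-epicatechin 3-O-(tri-O-benzylgallate)-(4β→8)-penta-O-benzyl-epigallocatechin 3-O-(tri-O-benzylgallate), middle unit 2R,3R with C4 as CH2 | O=C(O[C@@H]1Cc2c(OCc9ccccc9)cc(OCc9ccccc9)c([C@H]3c4c(OCc9ccccc9)cc(OCc9ccccc9)c(Br)c4O[C@H](c7ccc(OCc9ccccc9)c(OCc9ccccc9)c7)[C@@H]3OC(=O)c8cc(OCc9ccccc9)c(OCc9ccccc9)c(OCc9ccccc9)c8)c2O[C@@H]1c7cc(OCc9ccccc9)c(OCc9ccccc9)c(OCc9ccccc9)c7)c8cc(OCc9ccccc9)c(OCc9ccccc9)c(OCc9ccccc9)c8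
F2 | step 11 | 4β-(2-ethoxyethoxy) dimer, F1 with the alkoxy group at C4 of the middle unit trans to the 3-O-galloyl group | O=C(O[C@@H]1[C@@H](OCCOCC)c2c(OCc9ccccc9)cc(OCc9ccccc9)c([C@H]3c4c(OCc9ccccc9)cc(OCc9ccccc9)c(Br)c4O[C@H](c7ccc(OCc9ccccc9)c(OCc9ccccc9)c7)[C@@H]3OC(=O)c8cc(OCc9ccccc9)c(OCc9ccccc9)c(OCc9ccccc9)c8)c2O[C@@H]1c7cc(OCc9ccccc9)c(OCc9ccccc9)c(OCc9ccccc9)c7)c8cc(OCc9ccccc9)c(OCc9ccccc9)c(OCc9ccccc9)c8
F3 | step 5 | 4β-aryl ether, 8-bromo-4β-[3,5-bis(benzyloxy)phenoxy]-5,7,3',4'-tetra-O-benzylepicatechin 3-O-[3,4,5-tris(benzyloxy)benzoate] | c1(OCc9ccccc9)cc(OCc9ccccc9)cc(c1)O[C@H]3c4c(OCc9ccccc9)cc(OCc9ccccc9)c(Br)c4O[C@H](c7ccc(OCc9ccccc9)c(OCc9ccccc9)c7)[C@@H]3OC(=O)c8cc(OCc9ccccc9)c(OCc9ccccc9)c(OCc9ccccc9)c8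
F4 | step 12 | bromine-free perbenzyl trimer (20 with H at C8 of the top unit) | O=C(O[C@@H]1[C@@H](c5c(OCc9ccccc9)cc(OCc9ccccc9)c6c5O[C@H](c7ccc(OCc9ccccc9)c(OCc9ccccc9)c7)[C@@H](OC(=O)c8cc(OCc9ccccc9)c(OCc9ccccc9)c(OCc9ccccc9)c8)C6)c2c(OCc9ccccc9)cc(OCc9ccccc9)c([C@H]3c4c(OCc9ccccc9)cc(OCc9ccccc9)cc4O[C@H](c7ccc(OCc9ccccc9)c(OCc9ccccc9)c7)[C@@H]3OC(=O)c8cc(OCc9ccccc9)c(OCc9ccccc9)c(OCc9ccccc9)c8)c2O[C@@H]1c7cc(OCc9ccccc9)c(OCc9ccccc9)c(OCc9ccccc9)c7)c8cc(OCc9ccccc9)c(OCc9ccccc9)c(OCc9ccccc9)c8
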